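## Structural features

Hanultarin (19) is an open-chain lignan ester. A butane-1,4-diol chain carries a 4-hydroxy-3-methoxybenzyl group on each of C2 and C3, the oxygen on C1 is acylated by (E)-ferulic acid, and the oxygen on C4 is free. Three guaiacyl rings are present, two joined to the chain through benzylic CH2 groups and one through the cinnamate ester; none is fused or bridged. The only stereocentres are the adjacent tertiary carbons C2 and C3, both R. Without the acyl group the diol is C2-symmetric, so its two CH2OH groups are homotopic and acylation of either gives the same mono-ester. Fragile elements are the three free phenols (oxidation, competition in acylation), the conjugated (E)-alkene (hydrogenation, conjugate addition), the ester (base, transesterification) and the 1,4-diol (closure to a tetrahydrofuran in hot acid). The real difficulty is absolute and relative control of two contiguous, unfunctionalised CH centres in a flexible chain, followed by attachment of exactly one feruloyl group. Each stereocentre is one CH2 away from C1 of a guaiacyl ring, so the two aryl–CH2 bonds can be made last, at carbons that are not stereogenic, on a C2-symmetric six-carbon diacid. Traced backwards, the (2R,3R) diol, the (3R,4R) diacid and the (1R,2R) cyclohexene have the same spatial arrangement, because the priority order oxygen-bearing carbon > neighbouring stereocentre > CH2 > H holds at every stage.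

## Logic of the disconnections

19 from 18. The three aryl O–Si bonds are cut. The phenols must be masked while the ester is made, and aryl silyl ethers leave with buffered fluoride, which a cinnamate and a free primary alcohol tolerate. The gain is that acylation is done on a compound with one kind of free nucleophile. The demand is a near-neutral desilylation, since base would attack the ester.

18 from 14 and 17. The acyl C–O bond of the ester is cut. This keeps the cinnamate, which would not survive oxidative alkene cleavage, out of the core chemistry and leaves a C2-symmetric diol. The forward step must stop at mono-acylation; which oxygen reacts is irrelevant, and acyl migration would return the same compound.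

17 from 15 (through 16). Only the phenol O–Si bond is cut. The forward step silylates both acidic groups and must then hydrolyse the silyl ester alone.

14 from 13. The two alkyl O–Si bonds are cut. These groups carry the primary oxygens through oxidation, esterification and coupling. They must leave under acid without loss of the aryl silyl groups, hence tert-butyldimethylsilyl on the alkyl oxygens and triisopropylsilyl on the aryl oxygens.

13 from 9 and two molecules of 11 (through 12). Both aryl–CH2 bonds are cut. Each cut removes a ring and turns a benzylic carbon into the alpha-carbon of an activated carboxyl group; the C2 axis makes the two cuts one operation. The gain is a six-carbon aliphatic diacid derivative and one simple aryl iodide used twice. The demand is an sp3–sp2 coupling of two electrophiles that works twice on one molecule, tolerates silyl ethers and leaves the neighbouring stereocentres alone.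

11 from 10. The aryl O–Si bond is cut; the forward step is a plain silylation that makes the phenol inert to Zn, nickel and later acid.

9 from 8. The two acyl C–O(N) bonds are cut. The free diacid is the stable, storable compound, and the redox-active ester is made just before use. The forward step must activate both carboxyl groups without cleaving the gamma-silyloxy groups, which would lactonise.

8 from 7. The two carboxyl carbons are reconnected as a C=C bond, closing a cyclohexene. The open-chain syn relationship becomes a trans-1,2-disubstituted ring, for which reliable asymmetric cycloaddition exists. The forward step must cleave the alkene to the acid level in the presence of two silyl ethers.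

7 from 6, and 6 from 5. The O–Si bonds are cut, then the two CH2OH groups are raised to esters. This puts electron-withdrawing groups on the stereocentres, as a cycloaddition needs. The forward steps are a hydride reduction that must not epimerise the alpha-centres and a bis-silylation.

5 from 3 and 4. The two ring C–C bonds between the stereocentres and the allylic CH2 groups are cut in a retro-Diels–Alder sense. Both stereocentres then derive from an (E)-alkene, so trans is assured by the concerted mechanism. The demand is facial control, placed on the ester auxiliary and a Lewis acid.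

3 from 1 and 2. The two ester C–O bonds are cut, giving the diacid and the chiral alcohol; the forward step is an acid-catalysed esterification.

## Other disconnections considered

Alternative 1: The cut is the ring C–O bond of a beta-substituted gamma-butyrolactone, so the first stereocentre would come from desymmetrising the prochiral 3-(arylmethyl)cyclobutanone A1.
- Forward key step: a Baeyer–Villiger monooxygenase (flavin cofactor, NADPH recycling, O2) would insert oxygen beside one of the two enantiotopic CH2 groups of A1 and give lactone A2. Trans alkylation of the enolate of A2 with an arylmethyl halide and LiAlH4 opening would then reach the diol stage.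
- In its favour: the chiral agent is catalytic, the oxidant is air, and no auxiliary is attached or removed. On the source of chirality it is the better plan, since the chosen route consumes two equivalents of 2.
- Against it here: the key step sets only one stereocentre, and the second is formed at an enolisable carbon under substrate control. An enzyme with (R) preference for this substrate would have to be found by screening. A1 needs a ketene cycloaddition and a dechlorination. The methoxymethyl ethers would later have to come off with acid beside the cinnamate and the 1,4-diol.
- Comparison: structurally it makes the aryl–CH2 bonds first and the stereocentres afterwards, the reverse of the chosen order, and it does not use the C2 symmetry, as the two halves enter in different steps. Mechanistically it is a two-electron oxygen insertion through a flavin peroxide with migration of one CH2, against a radical and organonickel coupling. In total count to the diol stage the plans are about equal; the alternative's longest linear sequence would be roughly two steps shorter, a point in its favour.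

Alternative 2: Both bonds from the stereocentres to the benzylic carbons are cut, leaving the chiral butenolide acetal A3, the aryl dithiane A4 and the arylmethyl bromide A5.
- Forward key step: A4, lithiated with n-BuLi, would add to the beta carbon of A3 anti to the menthyloxy group, and the lactone enolate would be alkylated by A5 trans to the dithiane, giving A6. Raney Ni desulfurisation and LiAlH4 reduction of the lactone and acetal carbons would then give 14 with release of the auxiliary.
- In its favour: both stereocentres and both C–C bonds are made in one flask from three fragments, and only two steps separate A6 from 14. On convergence and longest linear sequence it is better than the chosen plan. The auxiliary is stoichiometric in both plans, so they are equal there.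
- Against it here: it needs cryogenic organolithium chemistry in the presence of aryl silyl ethers. The bonds are made at the stereocentres themselves, so the relative configuration rests on kinetic anti addition and trans alkylation, whereas in the chosen plan the stereocentres are spectators. It uses stoichiometric sulfur and a large excess of Raney Ni. A3 must be a single acetal epimer, and A4 and A5 are two different aryl building blocks, against one iodide used twice.
- Comparison: the mechanism is polar (carbanion conjugate addition, enolate alkylation) against radical capture at nickel. Total step count to 14 would be similar.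

Alternative 3: The two bonds from C2 and C3 to the future CH2O carbons are cut, leaving the symmetrical (E)-alkene A8, the metathesis dimer of the silylated allylarene A7.
- Forward key step: Pd(OCOCF3)2 with a chiral bis(oxazoline), CO, MeOH and p-benzoquinone would add two methoxycarbonyl groups syn across A8 to give diester A9; LiAlH4 would then give 14. A methoxycarbonyl complex of divalent palladium inserts the alkene, CO inserts into the alkyl–palladium bond, methanolysis releases zerovalent palladium, and the quinone reoxidises it.
- In its favour: it would be the shortest route by far (about four steps to 14 against nine), catalytic in the chiral agent, and would set both stereocentres at once. Syn addition to an (E)-alkene gives the required C2-symmetric diastereomer by mechanism. On step economy and atom economy it is clearly better than the chosen plan, and it uses the C2 symmetry equally well.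
- Against it here: 1,2-dialkyl internal alkenes insert slowly. The alkylpalladium intermediate has benzylic beta-hydrogens, so beta-hydride elimination and migration of the alkene into conjugation would compete. Enantiofacial discrimination of a symmetrical internal alkene at the level needed is not secured by known scope. Any (Z)-alkene in A8 would lead to the meso diester, and CO pressure is required.
- Comparison: the chosen plan is longer but each of its steps is of an established type on its substrate class.

Key step: step 8

Assumption: the sense of induction in step 2 is taken from the accepted model for Lewis-acid-bound dimenthyl fumarates (ester carbonyls s-trans to the alkene, diene approaching the face away from the isopropyl groups), by which the (−)-menthyl ester leads to the (1S,2S) adduct; the (+)-menthyl ester is therefore used for the (1R,2R) adduct, and the configuration would be confirmed by the sign of rotation of 6 before going on.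

## Route

Step 1
Reactants: 1 fumaric acid; 2 (+)-menthol [(1S,2R,5S)-2-isopropyl-5-methylcyclohexan-1-ol] (2.1 equiv)
Product: 3 di-(+)-menthyl fumarate [bis((1S,2R,5S)-2-isopropyl-5-methylcyclohexyl) (E)-but-2-enedioate]
Conditions: TsOH·H2O (cat.), toluene, reflux, azeotropic removal of water
Reagents that add atoms: none
Why: Fischer esterification driven by removal of water; only acyl C–O bonds form, so the (E)-alkene and the carbinol stereocentres of 2 are untouched.

Step 2
Reactants: 3 di-(+)-menthyl fumarate; 4 buta-1,3-diene (excess)
Product: 5 di-(+)-menthyl (1R,2R)-cyclohex-4-ene-1,2-dicarboxylate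
Conditions: Et2AlCl (2 equiv), toluene, −78 to −40 °C
Reagents that add atoms: none
Why: Lewis-acid-promoted Diels–Alder reaction; the trans relationship follows from suprafacial addition to the (E)-dienophile, and both menthyl groups shield the same face of the aluminium-bound s-trans diester, so the diene should add to the open face to give the (1R,2R) adduct. Crystallisation of 5 should raise its diastereomeric purity.

Step 3
Reactants: 5 di-(+)-menthyl (1R,2R)-cyclohex-4-ene-1,2-dicarboxylate
Product: 6 [(1R,2R)-cyclohex-4-ene-1,2-diyl]dimethanol
Conditions: LiAlH4, THF, 0 °C to reflux; aqueous NaOH work-up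
Reagents that add atoms: none
Why: Hydride reduction of both esters to primary alcohols; reduction is faster than enolisation and the trans isomer is the stable one, so the alpha-stereocentres should hold, and 2 is recovered.

Step 4
Reactants: 6 [(1R,2R)-cyclohex-4-ene-1,2-diyl]dimethanol
Product: 7 (4R,5R)-4,5-bis[(tert-butyldimethylsilyloxy)methyl]cyclohexene
Conditions: TBSCl (2.4 equiv), imidazole, DMF, rt
Reagents that add atoms: tert-butyldimethylsilyl chloride CC(C)(C)[Si](C)(C)Cl
Why: Standard silylation of two unhindered primary alcohols; no stereocentre is involved.

Step 5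
Reactants: 7 (4R,5R)-4,5-bis[(tert-butyldimethylsilyloxy)methyl]cyclohexene
Product: 8 (3R,4R)-3,4-bis[(tert-butyldimethylsilyloxy)methyl]hexanedioic acid
Conditions: RuCl3 hydrate (5 mol%), NaIO4 (4.5 equiv), EtOAc/MeCN/H2O, 0 °C to rt
Reagents that add atoms: sodium periodate [Na+].[O-]I(=O)(=O)=O; water O
Why: Ruthenium tetroxide formed in situ cleaves the cis-disubstituted ring alkene through a cyclic ruthenate ester and oxidises the resulting aldehydes to acids. Silyl ethers of primary alcohols are normally tolerated, and the saturated stereocentres are not touched.

Step 6
Reactants: 8 (3R,4R)-3,4-bis[(tert-butyldimethylsilyloxy)methyl]hexanedioic acid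
Product: 9 bis(1,3-dioxoisoindolin-2-yl) (3R,4R)-3,4-bis[(tert-butyldimethylsilyloxy)methyl]hexanedioate
Conditions: N-hydroxyphthalimide (2.2 equiv), N,N'-diisopropylcarbodiimide (2.4 equiv), DMAP (10 mol%), CH2Cl2, rt
Reagents that add atoms: N-hydroxyphthalimide O=C1c2ccccc2C(=O)N1O
Why: Carbodiimide-mediated (Steglich-type) esterification of both acids; neither stereocentre is alpha to a carbonyl, so activation cannot epimerise them.

Step 7
Reactants: 10 4-iodo-2-methoxyphenol
Product: 11 (4-iodo-2-methoxyphenoxy)triisopropylsilane
Conditions: TIPSCl (1.2 equiv), imidazole, DMF, rt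
Reagents that add atoms: triisopropylsilyl chloride CC(C)[Si](Cl)(C(C)C)C(C)C
Why: Silylation of a phenol; the hindered triisopropylsilyl group is chosen because it should survive Zn in DMA and the later acidic methanolysis yet leave with fluoride.

Step 8
Reactants: 9 bis(1,3-dioxoisoindolin-2-yl) (3R,4R)-3,4-bis[(tert-butyldimethylsilyloxy)methyl]hexanedioate; 11 (4-iodo-2-methoxyphenoxy)triisopropylsilane (3 equiv)
Product: 13 (2R,3R)-1,4-bis(tert-butyldimethylsilyloxy)-2,3-bis[3-methoxy-4-(triisopropylsilyloxy)benzyl]butane, via mono-arylated NHP ester 12 (not isolated)
Conditions: NiBr2(dme) (20 mol%), 4,4'-di-tert-butyl-2,2'-bipyridine (20 mol%), Zn powder (5 equiv), DMA, rt, inert atmosphere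
Reagents that add atoms: none
Why: This is a nickel-catalysed reductive cross-electrophile coupling; the closest known reaction type is the decarboxylative arylation of N-hydroxyphthalimide esters of primary acids with aryl iodides, here run at both ends of 9. Zerovalent nickel on the bipyridine adds oxidatively to the C–I bond of 11 to give an arylnickel iodide (divalent nickel), while a low-valent nickel species or Zn passes one electron to a phthalimide ester, which fragments to phthalimide anion, CO2 and a primary radical. The arylnickel species captures the radical to give an aryl(alkyl) complex of trivalent nickel, reductive elimination forms the aryl–CH2 bond, and Zn returns the resulting monovalent nickel to the zerovalent state. The first turnover gives 12, which re-enters the same cycle at its remaining ester to give 13. No ring closes and no stereocentre is formed; the two existing stereocentres are beta to the radical carbons and bear no bond that changes, so their configuration should be carried through. The selectivity needed is cross-coupling over biaryl formation, alkyl dimerisation and reduction of the radical to C–H. It is secured by the different activation modes of the partners (two-electron addition for the aryl iodide, one-electron reduction for the ester), by an excess of 11, and by the absence of a beta leaving group or an easily transferred hydrogen near the radical. Alkyl and aryl silyl ethers are inert to Zn and to the nickel catalyst in DMA.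

Step 9
Reactants: 13 (2R,3R)-1,4-bis(tert-butyldimethylsilyloxy)-2,3-bis[3-methoxy-4-(triisopropylsilyloxy)benzyl]butane
Product: 14 (2R,3R)-2,3-bis[3-methoxy-4-(triisopropylsilyloxy)benzyl]butane-1,4-diol
Conditions: camphorsulfonic acid (20 mol%), MeOH/CH2Cl2 (1:1), 0 °C to rt
Reagents that add atoms: none
Why: Acid-catalysed methanolysis removes primary alkyl tert-butyldimethylsilyl ethers much faster than hindered aryl triisopropylsilyl ethers, whose oxygen is poorly basic. At room temperature the 1,4-diol should not cyclise to the tetrahydrofuran.

Step 10
Reactants: 15 ferulic acid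
Product: 17 (E)-3-[4-(tert-butyldimethylsilyloxy)-3-methoxyphenyl]acrylic acid, via bis-silylated ferulate 16 (not isolated)
Conditions: TBSCl (2.5 equiv), imidazole, DMF, rt; then AcOH/THF/H2O (3:1:1), rt
Reagents that add atoms: tert-butyldimethylsilyl chloride CC(C)(C)[Si](C)(C)Cl
Why: Silylation of phenol and acid, then selective hydrolysis of the far more labile silyl ester in aqueous acetic acid, to which aryl silyl ethers are stable; the (E)-alkene is not involved.

Step 11
Reactants: 14 (2R,3R)-2,3-bis[3-methoxy-4-(triisopropylsilyloxy)benzyl]butane-1,4-diol (excess); 17 (E)-3-[4-(tert-butyldimethylsilyloxy)-3-methoxyphenyl]acrylic acid (0.7 equiv, added slowly)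
Product: 18 (2R,3R)-4-hydroxy-2,3-bis[3-methoxy-4-(triisopropylsilyloxy)benzyl]butyl (E)-3-[4-(tert-butyldimethylsilyloxy)-3-methoxyphenyl]acrylate
Conditions: EDC·HCl, DMAP (cat.), CH2Cl2, 0 °C to rt; unreacted 14 recovered and recycled
Reagents that add atoms: none
Why: Steglich esterification; the two hydroxyl groups of 14 are homotopic, so either gives the same 18 and acyl migration is degenerate. A deficit of 17 keeps the bis-ester low, and the phenols are silylated so only aliphatic oxygen can be acylated.

Step 12
Reactants: 18 (2R,3R)-4-hydroxy-2,3-bis[3-methoxy-4-(triisopropylsilyloxy)benzyl]butyl (E)-3-[4-(tert-butyldimethylsilyloxy)-3-methoxyphenyl]acrylate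
Product: 19 hanultarin [(2R,3R)-4-hydroxy-2,3-bis(4-hydroxy-3-methoxybenzyl)butyl (E)-3-(4-hydroxy-3-methoxyphenyl)acrylate]
Conditions: Bu4NF (3.3 equiv), AcOH (3.3 equiv), THF, 0 °C to rt
Reagents that add atoms: none
Why: Fluoride cleaves aryl silyl ethers quickly because phenoxide leaves silicon easily. Buffering with AcOH keeps the medium near neutral, so the cinnamate ester should be neither cleaved nor transesterified, and no stereocentre is touched.

## Compound list

1 | fumaric acid | OC(=O)/C=C/C(=O)O | starting material
2 | (+)-menthol, (1S,2R,5S)-2-isopropyl-5-methylcyclohexan-1-ol | O[C@H]1C[C@@H](C)CC[C@@H]1C(C)C | starting material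
3 | di-(+)-menthyl fumarate | O=C(/C=C/C(=O)O[C@H]1C[C@@H](C)CC[C@@H]1C(C)C)O[C@H]1C[C@@H](C)CC[C@@H]1C(C)C | intermediate
4 | buta-1,3-diene | C=CC=C | starting material
5 | di-(+)-menthyl (1R,2R)-cyclohex-4-ene-1,2-dicarboxylate | O=C(O[C@H]2C[C@@H](C)CC[C@@H]2C(C)C)[C@@H]1CC=CC[C@H]1C(=O)O[C@H]3C[C@@H](C)CC[C@@H]3C(C)C | intermediate
6 | [(1R,2R)-cyclohex-4-ene-1,2-diyl]dimethanol | OC[C@@H]1CC=CC[C@H]1CO | intermediate
7 | (4R,5R)-4,5-bis[(tert-butyldimethylsilyloxy)methyl]cyclohexene | CC(C)(C)[Si](C)(C)OC[C@@H]1CC=CC[C@H]1CO[Si](C)(C)C(C)(C)C | intermediate
8 | (3R,4R)-3,4-bis[(tert-butyldimethylsilyloxy)methyl]hexanedioic acid | CC(C)(C)[Si](C)(C)OC[C@H](CC(=O)O)[C@H](CO[Si](C)(C)C(C)(C)C)CC(=O)O | intermediate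
9 | bis(1,3-dioxoisoindolin-2-yl) (3R,4R)-3,4-bis[(tert-butyldimethylsilyloxy)methyl]hexanedioate | CC(C)(C)[Si](C)(C)OC[C@H](CC(=O)ON1C(=O)c2ccccc2C1=O)[C@H](CO[Si](C)(C)C(C)(C)C)CC(=O)ON1C(=O)c2ccccc2C1=O | intermediate
10 | 4-iodo-2-methoxyphenol | COc1cc(I)ccc1O | starting material
11 | (4-iodo-2-methoxyphenoxy)triisopropylsilane | COc1cc(I)ccc1O[Si](C(C)C)(C(C)C)C(C)C | intermediate
12 | 1,3-dioxoisoindolin-2-yl (3R,4R)-3,4-bis[(tert-butyldimethylsilyloxy)methyl]-5-[3-methoxy-4-(triisopropylsilyloxy)phenyl]pentanoate | CC(C)(C)[Si](C)(C)OC[C@H](Cc1ccc(O[Si](C(C)C)(C(C)C)C(C)C)c(OC)c1)[C@H](CO[Si](C)(C)C(C)(C)C)CC(=O)ON1C(=O)c2ccccc2C1=O | intermediate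
13 | (2R,3R)-1,4-bis(tert-butyldimethylsilyloxy)-2,3-bis[3-methoxy-4-(triisopropylsilyloxy)benzyl]butane | CC(C)(C)[Si](C)(C)OC[C@H](Cc1ccc(O[Si](C(C)C)(C(C)C)C(C)C)c(OC)c1)[C@H](CO[Si](C)(C)C(C)(C)C)Cc1ccc(O[Si](C(C)C)(C(C)C)C(C)C)c(OC)c1 | intermediate
14 | (2R,3R)-2,3-bis[3-methoxy-4-(triisopropylsilyloxy)benzyl]butane-1,4-diol | OC[C@H](Cc1ccc(O[Si](C(C)C)(C(C)C)C(C)C)c(OC)c1)[C@H](CO)Cc1ccc(O[Si](C(C)C)(C(C)C)C(C)C)c(OC)c1 | intermediate
15 | ferulic acid | COc1cc(/C=C/C(=O)O)ccc1O | starting material
16 | tert-butyldimethylsilyl (E)-3-[4-(tert-butyldimethylsilyloxy)-3-methoxyphenyl]acrylate | COc1cc(/C=C/C(=O)O[Si](C)(C)C(C)(C)C)ccc1O[Si](C)(C)C(C)(C)C | intermediate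
17 | (E)-3-[4-(tert-butyldimethylsilyloxy)-3-methoxyphenyl]acrylic acid | COc1cc(/C=C/C(=O)O)ccc1O[Si](C)(C)C(C)(C)C | intermediate
18 | (2R,3R)-4-hydroxy-2,3-bis[3-methoxy-4-(triisopropylsilyloxy)benzyl]butyl (E)-3-[4-(tert-butyldimethylsilyloxy)-3-methoxyphenyl]acrylate | COc1cc(/C=C/C(=O)OC[C@H](Cc2ccc(O[Si](C(C)C)(C(C)C)C(C)C)c(OC)c2)[C@H](CO)Cc2ccc(O[Si](C(C)C)(C(C)C)C(C)C)c(OC)c2)ccc1O[Si](C)(C)C(C)(C)C | intermediate
19 | hanultarin | COc1cc(/C=C/C(=O)OC[C@H](Cc2ccc(O)c(OC)c2)[C@H](CO)Cc2ccc(O)c(OC)c2)ccc1O | target

## Step count and risks

Total step count: 12. Longest linear sequence: 10 steps (1, 2, 3, 4, 5, 6, 8, 9, 11, 12).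

Step 8 (key step).
- What may go wrong: the electron-rich aryl iodide adds slowly to nickel, so reduction of the primary radical to C–H, reductive homocoupling of the iodide and hydrolysis of the activated ester may outrun the second coupling and leave mixtures of mono- and bis-arylated material. Slow closure of the second radical onto the arene installed in the first coupling is a lesser concern.
- Fallback: change from a two-electrophile coupling to a nucleophile–electrophile coupling. From 11, iodine–magnesium exchange with iPrMgCl·LiCl (THF, −20 °C) gives the arylmagnesium chloride F1, which ZnCl2 converts into the arylzinc chloride F2. F2 (3 equiv) and 9 are then joined with Fe(acac)3 and 1,2-bis(diphenylphosphino)benzene in THF, a known decarboxylative Negishi-type arylation of redox-active esters of primary acids. This removes Zn metal and the aryl homocoupling path, and returns to the route at 13.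

Step 11.
- What may go wrong: over-acylation to the bis-ester and incomplete conversion, since the two hydroxyl groups react with statistical selectivity; N-acylurea formation would also consume 17.
- Fallback: differentiate the oxygens before acylation. From 14, the monosodium alkoxide (NaH, 1 equiv, THF) is silylated with TBSCl to the mono-silyl ether F3, a protocol known to favour mono-protection of symmetrical diols. F3 is acylated with an excess of 17 (EDC·HCl, DMAP) to the fully silylated mono-ester F4. Camphorsulfonic acid in MeOH, as in step 9, removes the alkyl silyl group and returns to the route at 18.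

Step 2.
- What may go wrong: insufficient facial selectivity with the unsubstituted, sluggish diene, induction opposite to the model assumed, or Lewis-acid-induced oligomerisation of the diene.
- Fallback: make the racemate and resolve it. From 1 and 4, a thermal Diels–Alder reaction (AcOH, sealed vessel, about 110 °C) gives the racemic trans-diacid F5. Fractional crystallisation of its salts with one enantiomer of 1-phenylethylamine, with the fraction chosen by the sign of rotation of the liberated acid, gives the (1R,2R)-diacid F6. LiAlH4 in THF reduces F6 and returns to the route at 6.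

Step 5.
- What may go wrong: loss of a silyl group in the acidic aqueous oxidant followed by irreversible closure of the gamma-hydroxy acid to a lactone, or oxidation stalling at the aldehyde.
- Fallback: cleave and oxidise in two stages. From 7, ozonolysis (O3, CH2Cl2/MeOH, −78 °C; then Me2S) gives the dialdehyde F7. Pinnick oxidation (NaClO2, NaH2PO4, 2-methylbut-2-ene, tBuOH/H2O) at buffered mild pH then returns to the route at 8.

Further compounds

F1 | step 8 | [3-methoxy-4-(triisopropylsilyloxy)phenyl]magnesium chloride | COc1cc([Mg]Cl)ccc1O[Si](C(C)C)(C(C)C)C(C)C
F2 | step 8 | [3-methoxy-4-(triisopropylsilyloxy)phenyl]zinc chloride | COc1cc([Zn]Cl)ccc1O[Si](C(C)C)(C(C)C)C(C)C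
F3 | step 11 | (2R,3R)-4-(tert-butyldimethylsilyloxy)-2,3-bis[3-methoxy-4-(triisopropylsilyloxy)benzyl]butan-1-ol | CC(C)(C)[Si](C)(C)OC[C@H](Cc1ccc(O[Si](C(C)C)(C(C)C)C(C)C)c(OC)c1)[C@H](CO)Cc1ccc(O[Si](C(C)C)(C(C)C)C(C)C)c(OC)c1
F4 | step 11 | (2R,3R)-4-(tert-butyldimethylsilyloxy)-2,3-bis[3-methoxy-4-(triisopropylsilyloxy)benzyl]butyl (E)-3-[4-(tert-butyldimethylsilyloxy)-3-methoxyphenyl]acrylate | COc1cc(/C=C/C(=O)OC[C@H](Cc2ccc(O[Si](C(C)C)(C(C)C)C(C)C)c(OC)c2)[C@H](CO[Si](C)(C)C(C)(C)C)Cc2ccc(O[Si](C(C)C)(C(C)C)C(C)C)c(OC)c2)ccc1O[Si](C)(C)C(C)(C)C
F5 | step 2 | rac-trans-cyclohex-4-ene-1,2-dicarboxylic acid | OC(=O)[C@@H]1CC=CC[C@H]1C(=O)O.OC(=O)[C@H]1CC=CC[C@@H]1C(=O)O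
F6 | step 2 | (1R,2R)-cyclohex-4-ene-1,2-dicarboxylic acid | OC(=O)[C@@H]1CC=CC[C@H]1C(=O)O
F7 | step 5 | (3R,4R)-3,4-bis[(tert-butyldimethylsilyloxy)methyl]hexanedial | CC(C)(C)[Si](C)(C)OC[C@H](CC=O)[C@H](CO[Si](C)(C)C(C)(C)C)CC=O
A1 | alternative 1 | 3-[3-methoxy-4-(methoxymethoxy)benzyl]cyclobutan-1-one | O=C1CC(Cc2ccc(OCOC)c(OC)c2)C1
A2 | alternative 1 | (R)-4-[3-methoxy-4-(methoxymethoxy)benzyl]dihydrofuran-2(3H)-one | O=C1C[C@@H](Cc2ccc(OCOC)c(OC)c2)CO1
A3 | alternative 2 | (5R)-5-[(1R,2S,5R)-menthyloxy]furan-2(5H)-one | O=C1O[C@@H](O[C@@H]2C[C@H](C)CC[C@H]2C(C)C)C=C1
A4 | alternative 2 | 2-[3-methoxy-4-(triisopropylsilyloxy)phenyl]-1,3-dithiane | COc1cc(C2SCCCS2)ccc1O[Si](C(C)C)(C(C)C)C(C)C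
A5 | alternative 2 | [4-(bromomethyl)-2-methoxyphenoxy]triisopropylsilane | COc1cc(CBr)ccc1O[Si](C(C)C)(C(C)C)C(C)C
A6 | alternative 2 | (3R,4R,5R)-3-[3-methoxy-4-(triisopropylsilyloxy)benzyl]-4-{2-[3-methoxy-4-(triisopropylsilyloxy)phenyl]-1,3-dithian-2-yl}-5-[(1R,2S,5R)-menthyloxy]dihydrofuran-2(3H)-one | O=C1O[C@@H](O[C@@H]2C[C@H](C)CC[C@H]2C(C)C)[C@H](C2(c3ccc(O[Si](C(C)C)(C(C)C)C(C)C)c(OC)c3)SCCCS2)[C@H]1Cc1ccc(O[Si](C(C)C)(C(C)C)C(C)C)c(OC)c1
A7 | alternative 3 | (4-allyl-2-methoxyphenoxy)triisopropylsilane | C=CCc1ccc(O[Si](C(C)C)(C(C)C)C(C)C)c(OC)c1
A8 | alternative 3 | (E)-1,4-bis[3-methoxy-4-(triisopropylsilyloxy)phenyl]but-2-ene | COc1cc(C/C=C/Cc2ccc(O[Si](C(C)C)(C(C)C)C(C)C)c(OC)c2)ccc1O[Si](C(C)C)(C(C)C)C(C)C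
A9 | alternative 3 | dimethyl (2R,3R)-2,3-bis[3-methoxy-4-(triisopropylsilyloxy)benzyl]succinate | COC(=O)[C@H](Cc1ccc(O[Si](C(C)C)(C(C)C)C(C)C)c(OC)c1)[C@H](C(=O)OC)Cc1ccc(O[Si](C(C)C)(C(C)C)C(C)C)c(OC)c1
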